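## Retrosynthetic overview

1. The target is (3E,6R,8S)-1,11-di(furan-3-yl)-4,8-dimethylundec-3-en-6-yl acetate (undecene numbering C1–C11 is used below). The acetate comes from the C6 alcohol, and the alcohol from a C6 pinacol boronic ester with retention.
2. The key disconnection is C4–C5, with C6–C7 broken in the same operation. It is a palladium-catalysed enantioselective conjunctive cross-coupling of three parts: vinylboronic acid pinacol ester (C5, C6), the Grignard reagent of 3-[(4S)-5-bromo-4-methylpentyl]furan (C7–C11) and 3-[(3E)-4-bromopent-3-en-1-yl]furan (C1–C4).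
3. Enabling feature: the oxygen-bearing stereocentre C6 is tied through one methylene (C5) to the sp2 carbon C4 of the trisubstituted alkene. A vinylboron ate complex delivers exactly this C6(heteroatom)–C5H2–C4(sp2) triad when its boron-bearing carbon accepts a migrating alkyl group and its CH2 terminus accepts an alkenylpalladium. Both 3-furyl rings lie at least three carbons from the reacting atoms.
4. The C8 methyl centre is bought in (S)-3-bromo-2-methylpropan-1-ol and extended by a copper-catalysed Grignard coupling. The E-alkenyl bromide comes from syn hydrozirconation and bromination of 3-(pent-3-yn-1-yl)furan, itself made by Negishi coupling.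
5. No ring is formed at any stage: both furan rings are bought as 3-bromofuran.

Key step: step 8

Assumption: the (Rp,Rp) antipode of the MandyPhos ligand is taken to give the 6R boronic ester. If the sense of induction is the opposite with this alkyl migrating group, the (Sp,Sp) antipode is used and nothing else changes.

## Route

Step 1
Reactants: 1 3-bromofuran
Product: 3 2-(furan-3-yl)ethan-1-ol, via 3-furyllithium 2 (not isolated)
Conditions: n-BuLi, THF, -78 °C; ethylene oxide, BF3·OEt2, -78 °C; aq NaHCO3
Reagents that add atoms: ethylene oxide, C1CO1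
Why: Bromine–lithium exchange at -78 °C gives 3-furyllithium without drift of lithium to ring position 2, and the BF3-assisted SN2 opening of ethylene oxide by the organolithium is fast at that temperature.

Step 2
Reactants: 3 2-(furan-3-yl)ethan-1-ol
Product: 4 3-(2-bromoethyl)furan
Conditions: CBr4, PPh3, CH2Cl2, 0 °C
Reagents that add atoms: carbon tetrabromide, BrC(Br)(Br)Br
Why: The Appel reaction turns the primary alcohol into the bromide by SN2 attack on the alkoxyphosphonium salt under neutral conditions that spare the acid-sensitive furan.

Step 3
Reactants: 5 (2S)-3-bromo-2-methylpropan-1-ol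
Product: 6 (2S)-3-bromo-2-methylpropyl trifluoromethanesulfonate
Conditions: Tf2O, 2,6-lutidine, CH2Cl2, -78 to -20 °C; cold aqueous work-up, used at once
Reagents that add atoms: trifluoromethanesulfonic anhydride, O=S(=O)(OS(=O)(=O)C(F)(F)F)C(F)(F)F
Why: O-Sulfonylation of the primary alcohol with a hindered base installs a leaving group far better than the bromide in the same molecule, and the stereocentre bought with 5 takes no part.

Step 4
Reactants: 4 3-(2-bromoethyl)furan; 6 (2S)-3-bromo-2-methylpropyl trifluoromethanesulfonate
Product: 8 3-[(4S)-5-bromo-4-methylpentyl]furan, via 2-(furan-3-yl)ethylmagnesium bromide 7 (not isolated)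
Conditions: 4, Mg, THF, rt; then 6, Li2CuCl4 (5 mol %), THF, -78 to -20 °C
Reagents that add atoms: none
Why: In this copper-catalysed sp3–sp3 cross-coupling of a Grignard reagent with an alkyl sulfonate, the primary triflate is displaced at a temperature where the β-branched primary bromide is inert, and no bond to the stereocentre is broken.

Step 5
Reactants: 9 pent-3-yn-1-ol
Product: 10 5-iodopent-2-yne
Conditions: I2, PPh3, imidazole, CH2Cl2, 0 °C to rt
Reagents that add atoms: iodine, II
Why: Appel-type iodination replaces the primary hydroxyl group by SN2 displacement and leaves the internal alkyne untouched.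

Step 6
Reactants: 10 5-iodopent-2-yne; 1 3-bromofuran
Product: 12 3-(pent-3-yn-1-yl)furan, via pent-3-yn-1-ylzinc iodide 11 (not isolated)
Conditions: Zn dust (activated with Me3SiCl), LiCl, THF, 40 °C; then 1, Pd(OAc)2 (2 mol %), SPhos (4 mol %), THF, 50 °C
Reagents that add atoms: none
Why: LiCl-assisted zinc insertion into the primary iodide is followed by Negishi coupling with the heteroaryl bromide, in which the bulky biarylphosphine favours reductive elimination over β-hydride loss and the internal alkyne is a spectator.

Step 7
Reactants: 12 3-(pent-3-yn-1-yl)furan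
Product: 14 3-[(3E)-4-bromopent-3-en-1-yl]furan, via alkenylzirconocene chloride 13 (not isolated)
Conditions: Cp2Zr(H)Cl (excess), THF, rt to 45 °C; then NBS (matched to the hydride charge), -78 to 0 °C
Reagents that add atoms: N-bromosuccinimide, O=C1CCC(=O)N1Br
Why: Hydrozirconation is a syn addition whose regioisomers equilibrate, with excess hydride and gentle warming, toward zirconium on the less hindered methyl-bearing carbon, and bromodezirconation with retention then fixes the E geometry faster than NBS can attack the furan.

Step 8
Reactants: 8 3-[(4S)-5-bromo-4-methylpentyl]furan; 15 vinylboronic acid pinacol ester; 14 3-[(3E)-4-bromopent-3-en-1-yl]furan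
Product: 18 2-[(3E,6R,8S)-1,11-di(furan-3-yl)-4,8-dimethylundec-3-en-6-yl]-4,4,5,5-tetramethyl-1,3,2-dioxaborolane, via alkylmagnesium bromide 16 (not isolated), via vinylborate ate complex 17 (not isolated)
Conditions: 8, Mg, THF, rt; 15, NaOTf, THF, 0 °C to rt; then 14, Pd(OAc)2 (2 mol %), (Rp,Rp)-MandyPhos (Ar = 3,5-Me2-4-MeOC6H2, 2.4 mol %), THF, 60 °C
Reagents that add atoms: none
Why: Zerovalent palladium inserts into the C–Br bond of 14 with retention of the E geometry, sodium ion takes up the bromide, and the cationic alkenylpalladium binds the vinyl group of ate complex 17; this sets off a 1,2-metallate shift in which C7 moves from boron to the boron-bearing carbon C6, anti to the metal, while the CH2 terminus C5 becomes bound to palladium, and reductive elimination then forms C4–C5. The closest known reaction type is the enantioselective palladium/MandyPhos conjunctive cross-coupling of vinylboron ate complexes made from Grignard reagents with C(sp2) bromides in the presence of NaOTf, which is established for primary alkyl migrating groups and for alkenyl electrophiles. No ring is closed. The one new stereocentre, C6, is set by the chiral bisphosphine, which chooses the face of the vinyl group bound to palladium, and the anti course of the shift translates this choice into 6R; the C8 centre lies in the migrating group, is not touched and is too remote to override the catalyst. The step needs the metallate shift to win over direct transfer of vinyl or alkyl from boron to palladium and over β-hydride loss from the C5–palladium alkyl, which the four-coordinate pinacolato borate, the halide-free cationic palladium and the wide bite angle of the ligand (fast reductive elimination) should secure; the furans and the product alkene carry no reactive C–X bond and stay out. In one operation the whole C21 skeleton is joined from three simple parts, two C–C bonds are made, C6 is set and its C–B bond is placed where the acetoxy group has to stand.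

Step 9
Reactants: 18 2-[(3E,6R,8S)-1,11-di(furan-3-yl)-4,8-dimethylundec-3-en-6-yl]-4,4,5,5-tetramethyl-1,3,2-dioxaborolane
Product: 19 (3E,6R,8S)-1,11-di(furan-3-yl)-4,8-dimethylundec-3-en-6-ol
Conditions: H2O2 (30 %), NaOH (3 M), THF, 0 °C to rt
Reagents that add atoms: hydrogen peroxide, OO
Why: In this stereoretentive boronic ester oxidation, hydroperoxide adds to boron and C6 migrates from boron to oxygen with retention, while the furans and the trisubstituted alkene are inert to basic peroxide.

Step 10
Reactants: 19 (3E,6R,8S)-1,11-di(furan-3-yl)-4,8-dimethylundec-3-en-6-ol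
Product: 20 (3E,6R,8S)-1,11-di(furan-3-yl)-4,8-dimethylundec-3-en-6-yl acetate
Conditions: Ac2O, pyridine, DMAP (cat.), CH2Cl2, rt
Reagents that add atoms: acetic anhydride, CC(=O)OC(C)=O
Why: DMAP-catalysed O-acylation of the secondary alcohol breaks no bond at C6, so the configuration is kept.

## Compound list

1 | 3-bromofuran | Brc1ccoc1 | starting material
2 | 3-furyllithium | [Li]c1ccoc1 | intermediate
3 | 2-(furan-3-yl)ethan-1-ol | OCCc1ccoc1 | intermediate
4 | 3-(2-bromoethyl)furan | BrCCc1ccoc1 | intermediate
5 | (2S)-3-bromo-2-methylpropan-1-ol | BrC[C@@H](C)CO | starting material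
6 | (2S)-3-bromo-2-methylpropyl trifluoromethanesulfonate | BrC[C@@H](C)COS(=O)(=O)C(F)(F)F | intermediate
7 | 2-(furan-3-yl)ethylmagnesium bromide | Br[Mg]CCc1ccoc1 | intermediate
8 | 3-[(4S)-5-bromo-4-methylpentyl]furan | BrC[C@@H](C)CCCc1ccoc1 | intermediate
9 | pent-3-yn-1-ol | CC#CCCO | starting material
10 | 5-iodopent-2-yne | CC#CCCI | intermediate
11 | pent-3-yn-1-ylzinc iodide | CC#CCC[Zn]I | intermediate
12 | 3-(pent-3-yn-1-yl)furan | CC#CCCc1ccoc1 | intermediate
13 | chlorobis(cyclopentadienyl)[(2E)-5-(furan-3-yl)pent-2-en-2-yl]zirconium (cyclopentadienyl rings drawn σ-bound) | Cl[Zr](C1C=CC=C1)(C1C=CC=C1)/C(C)=C/CCc1ccoc1 | intermediate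
14 | 3-[(3E)-4-bromopent-3-en-1-yl]furan | Br/C(C)=C/CCc1ccoc1 | intermediate
15 | vinylboronic acid pinacol ester (2-ethenyl-4,4,5,5-tetramethyl-1,3,2-dioxaborolane) | C=CB1OC(C)(C)C(C)(C)O1 | starting material
16 | [(2S)-5-(furan-3-yl)-2-methylpentyl]magnesium bromide | Br[Mg]C[C@@H](C)CCCc1ccoc1 | intermediate
17 | sodium ethenyl[(2R)-5-(furan-3-yl)-2-methylpentyl](pinacolato)borate | C=C[B-]1(C[C@@H](C)CCCc2ccoc2)OC(C)(C)C(C)(C)O1.[Na+] | intermediate
18 | 2-[(3E,6R,8S)-1,11-di(furan-3-yl)-4,8-dimethylundec-3-en-6-yl]-4,4,5,5-tetramethyl-1,3,2-dioxaborolane | CC1(C)OB(OC1(C)C)[C@@H](C/C(C)=C/CCc1ccoc1)C[C@@H](C)CCCc1ccoc1 | intermediate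
19 | (3E,6R,8S)-1,11-di(furan-3-yl)-4,8-dimethylundec-3-en-6-ol | O[C@@H](C/C(C)=C/CCc1ccoc1)C[C@@H](C)CCCc1ccoc1 | intermediate
20 | (3E,6R,8S)-1,11-di(furan-3-yl)-4,8-dimethylundec-3-en-6-yl acetate | CC(=O)O[C@@H](C/C(C)=C/CCc1ccoc1)C[C@@H](C)CCCc1ccoc1 | target

## Step count and risks

Total step count: 10.
Longest linear sequence: 6 steps (1, 2, 4, 8, 9, 10). The branch 5, 6, 7, 8, 9, 10 has the same length.

**Steps most likely to fail**

**Step 8.**
- What may go wrong: residual halide may block the cationic palladium pathway. Vinyl or alkyl may pass directly from boron to palladium. The C5–palladium alkyl may lose a β-hydride. Facial selection at C6 may be weak.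
- Fallback: it sets out from 8 and comes back at 18. It builds the C6–B centre first and forms the same C4–C5 bond afterwards.
  - The Grignard reagent 16 made from 8 is coupled with vinyl bromide in a Kumada-type alkenylation (Fe(acac)3, THF/NMP, 0 °C). This gives 3-[(4S)-4-methylhept-6-en-1-yl]furan F1.
  - Platinum-catalysed enantioselective diboration of the terminal alkene follows (Pt(dba)3, a TADDOL-derived phosphonite in the antipode that matches the C6 configuration, B2pin2, THF, 60 °C). This gives 3-[(4S,6S)-4-methyl-6,7-bis(4,4,5,5-tetramethyl-1,3,2-dioxaborolan-2-yl)heptyl]furan F2.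
  - The primary C–B bond of F2 is activated by the neighbouring boronic ester. It is coupled selectively with 14 in a Suzuki–Miyaura reaction (Pd(OAc)2, RuPhos, KOH, THF/H2O, 70 °C), which leads to 18.

**Step 7.**
- What may go wrong: the two regioisomeric alkenylzirconium species may equilibrate incompletely, so that part of the bromine ends on the wrong alkene carbon. The furan ring may also be brominated by NBS.

**Step 4.**
- What may go wrong: the primary triflate may decay before it couples. The Grignard reagent may also displace the bromide of 6 or of the product.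
- Fallback: it sets out from 1 and comes back at 8. It sets the methyl centre with an auxiliary and joins the furan by another bond.
  - Evans alkylation of commercial (R)-4-benzyl-3-propionyloxazolidin-2-one with allyl iodide (NaN(SiMe3)2, THF, -78 °C) gives (4R)-4-benzyl-3-[(2S)-2-methylpent-4-enoyl]-1,3-oxazolidin-2-one F3.
  - Reduction with LiBH4 (Et2O, MeOH, 0 °C) gives (2S)-2-methylpent-4-en-1-ol F4.
  - Hydroboration with 9-BBN-H (2 equiv, THF) is followed by B-alkyl Suzuki–Miyaura coupling with 1 (PdCl2(dppf), K3PO4, DMF/THF/H2O, 50 °C). This gives (2S)-5-(furan-3-yl)-2-methylpentan-1-ol F5.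
  - An Appel reaction (CBr4, PPh3, CH2Cl2, 0 °C) leads to 8.

## Further compounds

F1 | step 8 | 3-[(4S)-4-methylhept-6-en-1-yl]furan | C=CC[C@@H](C)CCCc1ccoc1
F2 | step 8 | 3-[(4S,6S)-4-methyl-6,7-bis(4,4,5,5-tetramethyl-1,3,2-dioxaborolan-2-yl)heptyl]furan | CC1(C)OB(OC1(C)C)[C@@H](CB2OC(C)(C)C(C)(C)O2)C[C@@H](C)CCCc1ccoc1
F3 | step 4 | (4R)-4-benzyl-3-[(2S)-2-methylpent-4-enoyl]-1,3-oxazolidin-2-one | C=CC[C@H](C)C(=O)N1[C@H](Cc2ccccc2)COC1=O
F4 | step 4 | (2S)-2-methylpent-4-en-1-ol | C=CC[C@H](C)CO
F5 | step 4 | (2S)-5-(furan-3-yl)-2-methylpentan-1-ol | OC[C@@H](C)CCCc1ccoc1
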